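Locants are germacrane locants: ring C1–C10; lactone O6–C12(=O)–C11(=C13H2)–C7; C14 on C10; C15 on C4. The retrosynthesis cuts, in order: lactone O6–C12 (back to a C12 allylic alcohol), C9–C10 together with the O8–acyl bond, C5–C6, C7–C11, C1=C10.
Enabling feature: C9(OH)–C8(O-acyl) is a syn-1,2-diol. C9 is bonded to the sp2 carbon C10, and its other neighbour C7 is fully substituted. This is the retron of a terminal C8–C9 epoxide (O8 as ring oxygen) lithiated at C9, plus an alkenylboronate at C10. Because C7 has no hydrogen, β-elimination of the epoxide is impossible.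
Forward: three pieces give an acyclic C1–C13 chain. C9–Li adds to boron and closes an eleven-membered boracycle. The shift of C10 from boron to C9 contracts this to the ten-membered carbocycle and expels boron from the ring. O8 appears as the only alkoxide and takes the angelate, boron becomes O9, and the γ-lactone is closed last by oxidation.
Stereochemistry: C8 comes from L-erythrulose, C7 and C6 from chelate-controlled additions, and C9 from the stereospecific lithiation–borylation–migration. C1=C10 (Z) comes from Stork–Zhao olefination, C4=C5 (E) from syn-carboalumination, and the angelate geometry from the reagent.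

Key step: step 13

Remark: lactol 29 is taken as a C12 epimer mixture (its SMILES leaves C12 open); both epimers give 30.

Step 1
Reactants: 1 pent-4-yn-1-ol
Product: 2 pent-4-ynal
Conditions: IBX, EtOAc, 80 °C
Reagents that add atoms: none
Why: IBX oxidation takes the primary alcohol to the aldehyde without over-oxidation and does not touch the terminal alkyne.

Step 2
Reactants: 2 pent-4-ynal
Product: 3 (Z)-6-iodohept-5-en-1-yne
Conditions: EtPPh3I, n-BuLi, THF, rt; I2, −78 °C; NaN(SiMe3)2, −20 °C; then 2, −78 °C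
Reagents that add atoms: ethyltriphenylphosphonium iodide, CC[P+](c1ccccc1)(c1ccccc1)c1ccccc1.[I-]; iodine, II
Why: Stork–Zhao olefination with the α-iodoethylidene ylide is kinetically Z-selective, so iodine ends up cis to the C2 chain and the C1=C10 geometry of the target is fixed here.

Step 3
Reactants: 4 2-bromoprop-2-en-1-ol
Product: 5 (2-bromoallyloxy)(tert-butyl)dimethylsilane
Conditions: TBSCl, imidazole, CH2Cl2, 0 °C to rt
Reagents that add atoms: tert-butyldimethylsilyl chloride, CC(C)(C)[Si](C)(C)Cl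
Why: Standard imidazole-promoted silylation masks O12 for the organometallic steps.

Step 4
Reactants: 6 L-erythrulose
Product: 7 3,4-O-isopropylidene-L-erythrulose
Conditions: 2,2-dimethoxypropane, camphorsulfonic acid (cat.), acetone, rt
Reagents that add atoms: 2,2-dimethoxypropane, COC(C)(C)OC
Why: Acid-catalysed transketalisation ties the vicinal O8/O9 diol into the favoured five-membered dioxolane, leaves the primary O6 hydroxyl free and does not touch the C8 stereocentre taken from the chiral pool.

Step 5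
Reactants: 7 3,4-O-isopropylidene-L-erythrulose
Product: 8 1-O-triethylsilyl-3,4-O-isopropylidene-L-erythrulose
Conditions: Et3SiCl, imidazole, CH2Cl2, 0 °C
Reagents that add atoms: chlorotriethylsilane, CC[Si](Cl)(CC)CC
Why: Silylation of the remaining primary hydroxyl with a bulky non-chelating group leaves O8 as the only donor for chelation in the next step.

Step 6
Reactants: 5 (2-bromoallyloxy)(tert-butyl)dimethylsilane; 8 1-O-triethylsilyl-3,4-O-isopropylidene-L-erythrulose
Product: 11 C7 tertiary alcohol (C6–C9/C11–C13 block; O7/O8 erythro), via alkenyllithium 9 (not isolated), via alkenylmagnesium bromide 10 (not isolated)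
Conditions: 5, t-BuLi (2 equiv), Et2O, −78 °C; MgBr2·OEt2, −78 to 0 °C; 8, CH2Cl2/Et2O, −78 °C; aq NH4Cl
Reagents that add atoms: none
Why: After bromine–lithium exchange and transmetallation, the alkenylmagnesium reagent adds under Cram-chelate control, with magnesium bridging the ketone oxygen and dioxolane O8 so that attack from the face of H8 (anti to C9) sets C7 with O7 and O8 erythro.

Step 7
Reactants: 11 C7 tertiary alcohol
Product: 12 C6 aldehyde (α-hydroxy aldehyde with quaternary C7)
Conditions: (COCl)2, DMSO, CH2Cl2, −78 to −40 °C; Et3N, to 0 °C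
Reagents that add atoms: none
Why: Swern oxidation applied directly to a primary triethylsilyl ether exchanges the labile silyl group for the alkoxysulfonium ion and gives the aldehyde in one operation, while the TBS ether, the tertiary hydroxyl and the ketal are inert and C7 has no hydrogen to epimerise.

Step 8
Reactants: 3 (Z)-6-iodohept-5-en-1-yne; 12 C6 aldehyde
Product: 14 seco-germacrane C6,C7-diol (4E,1(10)Z; C10 iodide), via alkenylalane 13 (not isolated)
Conditions: 3, Me3Al (3 equiv), Cp2ZrCl2 (0.2 equiv), CH2Cl2, 0 °C to rt; then 12, −78 to −20 °C; aq potassium sodium tartrate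
Reagents that add atoms: trimethylaluminium, C[Al](C)C
Why: Negishi zirconium-catalysed syn-carboalumination puts C15 on C4 and aluminium on C5 (E geometry), and the alkenylalane then adds to the aldehyde, held in a five-membered O6–Al–O7 chelate, from the face of the flat C11 alkenyl group anti to the dioxolanyl C8, which sets C6.

Step 9
Reactants: 14 seco-germacrane C6,C7-diol
Product: 16 fully protected iodide (O6-TBS; O7-TES; O12-TBS; O8/O9 acetonide), via O6 TBS ether 15 (not isolated)
Conditions: TBSOTf (1.1 equiv), 2,6-lutidine, CH2Cl2, −78 °C; then Et3SiOTf (2 equiv), −78 to 0 °C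
Reagents that add atoms: tert-butyldimethylsilyl triflate, CC(C)(C)[Si](C)(C)OS(=O)(=O)C(F)(F)F; triethylsilyl triflate, CC[Si](CC)(CC)OS(=O)(=O)C(F)(F)F
Why: Silyl triflate/2,6-lutidine silylation in order of steric demand (TBS on the secondary allylic O6, the smaller TES on the tertiary O7) removes every acidic O–H before the strong-base steps.

Step 10
Reactants: 16 fully protected iodide
Product: 18 (E)-C10 alkenyl pinacol boronate (acetonide), via C10 alkenyllithium 17 (not isolated)
Conditions: t-BuLi (2.1 equiv), Et2O, −78 °C; i-PrOBpin, −78 °C to rt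
Reagents that add atoms: 2-isopropoxy-4,4,5,5-tetramethyl-1,3,2-dioxaborolane, CC(C)OB1OC(C)(C)C(C)(C)O1
Why: Iodine–lithium exchange and borylation of the alkenyllithium with an isopropoxy boronate both go with retention, so boron takes the place of iodine cis to C2.

Step 11
Reactants: 18 (E)-C10 alkenyl pinacol boronate (acetonide)
Product: 19 C8,C9-diol boronate
Conditions: Zn(NO3)2·6H2O, MeCN, 50 °C
Reagents that add atoms: none
Why: Mild Lewis-acid hydrolysis cleaves the unhindered terminal isopropylidene ketal faster than the hindered silyl ethers or the pinacol boronate.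

Step 12
Reactants: 19 C8,C9-diol boronate
Product: 21 terminal C8–C9 epoxide boronate, via C9 tosylate 20 (not isolated)
Conditions: TsCl, Et3N, Bu2SnO (cat.), CH2Cl2, 0 °C; then K2CO3, MeOH, 0 °C
Reagents that add atoms: none
Why: Tin-acetal-catalysed sulfonylation picks the primary O9 of the terminal diol, and base-induced 3-exo-tet Williamson closure by O8 gives the epoxide with the C8–O8 bond, and hence C8, untouched.

Step 13
Reactants: 21 terminal C8–C9 epoxide boronate
Product: 25 ten-membered C9 boronate C8 angelate, via lithiated epoxide 22 (not isolated), via cyclic boronate complex 23 (not isolated), via lithium C8 alkoxide 24 (not isolated)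
Conditions: LiTMP (lithium 2,2,6,6-tetramethylpiperidide, 1.6 equiv, slow addition), THF (0.003 M), −30 °C; cool to −78 °C, angelic anhydride (3 equiv); warm to rt
Reagents that add atoms: angelic anhydride, C/C=C(/C)C(=O)OC(=O)/C(C)=C\C
Why: Proposed new method: LiTMP removes the C9 hydrogen trans to C7 of the terminal epoxide (α-lithiation is the only path because C7 has no hydrogen for β-elimination), the carbenoid carbon is trapped at once by the alkenylboronate at the other chain end to give the eleven-membered boronate complex 23, and its only carbon ligand able to migrate, C10, shifts from boron to C9 anti to the C9–O8 bond, so that boron leaves the ring, the ten-membered carbocycle closes and the epoxide strain pays for the medium-ring strain. The closest known reaction type is the intermolecular homologation of boronic esters with LiTMP-lithiated terminal epoxides (lithiation–borylation with 1,2-metallate rearrangement), which gives syn-1,2-diols after oxidation; new here are the intramolecular ring-contracting setting and the acyl quench. Mode of closure: the eleven-membered ring forms by addition of C9–Li to trigonal boron, a capture with an early transition state run at high dilution, and the ten-membered ring forms by an invertive SN2-type 1,2-shift at C9 inside that ring. C9 is set stereospecifically (retention in the C–Li to C–B exchange, inversion in the shift, hence boron syn to O8), C8 is untouched, and the migrating sp2 carbon keeps the Z geometry of C1=C10. The step needs ring-forming capture to outrun carbenoid decay and oligomerisation (dilution, slow base addition, trap in the same molecule), needs the base to find no other acidic site (all hydroxyls silylated, no carbonyl group present), and needs acylation at O8 only, which is secured because O8 is the only alkoxide formed and the anhydride is already present when 23 rearranges on warming.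

Step 14
Reactants: 25 ten-membered C9 boronate C8 angelate
Product: 26 ten-membered C9 alcohol C8 angelate (O6-TBS; O7-TES; O12-TBS)
Conditions: 30% aq H2O2, pH 7 phosphate buffer, THF, 0 °C
Reagents that add atoms: hydrogen peroxide, OO
Why: Peroxide oxidation of the secondary allylic boronate is a 1,2-shift from boron to oxygen with retention, so O9 takes the place of boron syn to O8, and the neutral buffer spares the angelate and prevents acyl migration.

Step 15
Reactants: 26 ten-membered C9 alcohol C8 angelate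
Product: 27 6,7,9,12-tetraol 8-angelate
Conditions: HF·pyridine, pyridine, THF, 0 °C to rt
Reagents that add atoms: none
Why: Buffered fluoride-mediated desilylation removes all three silyl ethers under weakly acidic conditions that avoid acyl migration and transannular cyclisation of the 1(10),4-diene.

Step 16
Reactants: 27 6,7,9,12-tetraol 8-angelate
Product: 30 CNP0292337.1, via C12 enal 28 (not isolated), via C12 lactol 29 (not isolated)
Conditions: TEMPO (cat.), PhI(OAc)2, CH2Cl2, rt
Reagents that add atoms: none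
Why: In this TEMPO/PhI(OAc)2 oxidative lactonisation the oxoammonium salt oxidises the primary allylic O12 alcohol much faster than the secondary ones, the enal is trapped by the cis-disposed O6 hydroxyl as the five-membered lactol, and the lactol is oxidised to the α-methylene-γ-lactone.

Compound list
1 | pent-4-yn-1-ol | C#CCCCO | starting material
2 | pent-4-ynal | C#CCCC=O | intermediate
3 | (Z)-6-iodohept-5-en-1-yne (C1–C5, C10, C14) | C#CCC/C=C(/C)I | intermediate
4 | 2-bromoprop-2-en-1-ol | C=C(Br)CO | starting material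
5 | (2-bromoallyloxy)(tert-butyl)dimethylsilane (C11–C13) | C=C(Br)CO[Si](C)(C)C(C)(C)C | intermediate
6 | L-erythrulose, (3S)-1,3,4-trihydroxybutan-2-one (C6–C9) | OCC(=O)[C@@H](O)CO | starting material
7 | 3,4-O-isopropylidene-L-erythrulose, 1-[(4S)-2,2-dimethyl-1,3-dioxolan-4-yl]-2-hydroxyethanone | OCC(=O)[C@@H]1COC(C)(C)O1 | intermediate
8 | 1-O-triethylsilyl-3,4-O-isopropylidene-L-erythrulose | CC[Si](CC)(CC)OCC(=O)[C@@H]1COC(C)(C)O1 | intermediate
9 | 3-(TBS-oxy)prop-1-en-2-yllithium | [Li]C(=C)CO[Si](C)(C)C(C)(C)C | intermediate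
10 | 3-(TBS-oxy)prop-1-en-2-ylmagnesium bromide | Br[Mg]C(=C)CO[Si](C)(C)C(C)(C)C | intermediate
11 | (3R)-2-(TBS-oxymethyl)-3-[(4S)-2,2-dimethyl-1,3-dioxolan-4-yl]-4-(TES-oxy)but-1-en-3-ol (C7 as in the target) | CC[Si](CC)(CC)OC[C@](O)(C(=C)CO[Si](C)(C)C(C)(C)C)[C@@H]1COC(C)(C)O1 | intermediate
12 | C6 aldehyde: 2-hydroxy-2-[(4S)-2,2-dimethyl-1,3-dioxolan-4-yl]-3-(TBS-oxymethyl)but-3-enal (C7, C8 as in the target) | O=C[C@](O)(C(=C)CO[Si](C)(C)C(C)(C)C)[C@@H]1COC(C)(C)O1 | intermediate
13 | dimethyl[(1E,5Z)-6-iodo-2-methylhepta-1,5-dienyl]alane | C[Al](C)/C=C(\C)CC/C=C(/C)I | intermediate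
14 | seco-germacrane (C9/C10 open) 6,7-diol: 4E,1(10)Z-diene, C10 iodide, O8/O9 acetonide, O12-TBS; C6, C7, C8 as in the target | O[C@@H](/C=C(\C)CC/C=C(/C)I)[C@](O)(C(=C)CO[Si](C)(C)C(C)(C)C)[C@@H]1COC(C)(C)O1 | intermediate
15 | O6-TBS ether of 14 (O7 free) | CC(C)(C)[Si](C)(C)O[C@@H](/C=C(\C)CC/C=C(/C)I)[C@](O)(C(=C)CO[Si](C)(C)C(C)(C)C)[C@@H]1COC(C)(C)O1 | intermediate
16 | O6-TBS O7-TES ether of 14 | CC(C)(C)[Si](C)(C)O[C@@H](/C=C(\C)CC/C=C(/C)I)[C@](O[Si](CC)(CC)CC)(C(=C)CO[Si](C)(C)C(C)(C)C)[C@@H]1COC(C)(C)O1 | intermediate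
17 | C10 alkenyllithium from 16 (lithium cis to C2) | CC(C)(C)[Si](C)(C)O[C@@H](/C=C(\C)CC/C=C(/C)[Li])[C@](O[Si](CC)(CC)CC)(C(=C)CO[Si](C)(C)C(C)(C)C)[C@@H]1COC(C)(C)O1 | intermediate
18 | C10 pinacol boronate (boron cis to C2), O8/O9 acetonide | CC(C)(C)[Si](C)(C)O[C@@H](/C=C(\C)CC/C=C(/C)B2OC(C)(C)C(C)(C)O2)[C@](O[Si](CC)(CC)CC)(C(=C)CO[Si](C)(C)C(C)(C)C)[C@@H]1COC(C)(C)O1 | intermediate
19 | C10 pinacol boronate, free C8,C9-diol | CC(C)(C)[Si](C)(C)O[C@@H](/C=C(\C)CC/C=C(/C)B2OC(C)(C)C(C)(C)O2)[C@](O[Si](CC)(CC)CC)(C(=C)CO[Si](C)(C)C(C)(C)C)[C@@H](O)CO | intermediate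
20 | C9 p-toluenesulfonate of 19 | CC(C)(C)[Si](C)(C)O[C@@H](/C=C(\C)CC/C=C(/C)B2OC(C)(C)C(C)(C)O2)[C@](O[Si](CC)(CC)CC)(C(=C)CO[Si](C)(C)C(C)(C)C)[C@@H](O)COS(=O)(=O)c1ccc(C)cc1 | intermediate
21 | terminal C8–C9 epoxide (ring oxygen O8) with C10 pinacol boronate | CC(C)(C)[Si](C)(C)O[C@@H](/C=C(\C)CC/C=C(/C)B2OC(C)(C)C(C)(C)O2)[C@](O[Si](CC)(CC)CC)(C(=C)CO[Si](C)(C)C(C)(C)C)[C@@H]1CO1 | intermediate
22 | C9-lithiated epoxide (lithium trans to C7) | CC(C)(C)[Si](C)(C)O[C@@H](/C=C(\C)CC/C=C(/C)B2OC(C)(C)C(C)(C)O2)[C@](O[Si](CC)(CC)CC)(C(=C)CO[Si](C)(C)C(C)(C)C)[C@H]1O[C@@H]1[Li] | intermediate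
23 | eleven-membered cyclic lithium boronate complex (ring C1–C8, C9, B, C10; epoxide intact) | CC(C)(C)[Si](C)(C)O[C@H]1/C=C(\C)CC/C=C(/C)[B-]2(OC(C)(C)C(C)(C)O2)[C@H]3O[C@@H]3[C@@]1(O[Si](CC)(CC)CC)C(=C)CO[Si](C)(C)C(C)(C)C.[Li+] | intermediate
24 | ten-membered ring, C9 pinacol boronate, lithium C8 alkoxide | CC(C)(C)[Si](C)(C)O[C@H]1/C=C(\C)CC/C=C(/C)[C@@H](B2OC(C)(C)C(C)(C)O2)[C@H]([O-])[C@@]1(O[Si](CC)(CC)CC)C(=C)CO[Si](C)(C)C(C)(C)C.[Li+] | intermediate
25 | (1(10)Z,4E)-germacra-1(10),4,11(13)-triene: C9 pinacol boronate, O8 angelate, O6-TBS, O7-TES, O12-TBS | CC(C)(C)[Si](C)(C)O[C@H]1/C=C(\C)CC/C=C(/C)[C@@H](B2OC(C)(C)C(C)(C)O2)[C@H](OC(=O)/C(C)=C\C)[C@@]1(O[Si](CC)(CC)CC)C(=C)CO[Si](C)(C)C(C)(C)C | intermediate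
26 | as 25 with C9–OH in place of boron (C6–C9 as in the target) | CC(C)(C)[Si](C)(C)O[C@H]1/C=C(\C)CC/C=C(/C)[C@@H](O)[C@H](OC(=O)/C(C)=C\C)[C@@]1(O[Si](CC)(CC)CC)C(=C)CO[Si](C)(C)C(C)(C)C | intermediate
27 | (1(10)Z,4E)-germacra-1(10),4,11(13)-triene-6,7,8,9,12-pentol 8-angelate | O[C@H]1/C=C(\C)CC/C=C(/C)[C@@H](O)[C@H](OC(=O)/C(C)=C\C)[C@@]1(O)C(=C)CO | intermediate
28 | C12 enal of 27 | O[C@H]1/C=C(\C)CC/C=C(/C)[C@@H](O)[C@H](OC(=O)/C(C)=C\C)[C@@]1(O)C(=C)C=O | intermediate
29 | 6,12-lactol (C12 epimers) | C=C1C(O)O[C@H]2/C=C(\C)CC/C=C(/C)[C@@H](O)[C@H](OC(=O)/C(C)=C\C)[C@@]12O | intermediate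
30 | CNP0292337.1, (6S,7R,8S,9R)-8-angeloyloxy-7,9-dihydroxygermacra-1(10)Z,4E,11(13)-trien-6,12-olide | C=C1C(=O)O[C@H]2/C=C(\C)CC/C=C(/C)[C@@H](O)[C@H](OC(=O)/C(C)=C\C)[C@@]12O | target

Total step count: 16. Longest linear sequence: 13 steps (steps 4 to 16, from L-erythrulose).

Steps most likely to fail

Step 13. Decay of the lithiated epoxide, intermolecular boronate formation or allylic deprotonation next to boron may outrun the ring-forming capture, or the shift may be slow in the crowded complex.
Fallback (known chemistry, same bond, from 16 back to 26):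
- The acetonide of 16 is cleaved (Zn(NO3)2·6H2O, MeCN) to the iodo C8,C9-diol F1.
- The primary hydroxyl is silylated (Et3SiCl, imidazole, −20 °C) to the O9 TES ether F2.
- O8 is esterified with the mixed anhydride of angelic acid and 2,4,6-trichlorobenzoyl chloride (Et3N, toluene, 80 °C, Yamaguchi type) to the O8 angelate F3.
- The primary TES ether is oxidised directly under Swern conditions to the α-angeloyloxy C9 aldehyde F4.
- A Nozaki–Hiyama–Kishi macrocyclisation (CrCl2, NiCl2 cat., DMSO, high dilution) joins C10 to C9 and gives 26. C9 epimers, if formed, are separated there.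

Step 14. β-Elimination of boron and the C8 acyloxy group from the peroxide–boronate complex may compete with the carbon-to-oxygen shift.
Fallback (from 24 back to 27):
- The rearranged mixture is quenched with aq NH4Cl instead of the anhydride to give the β-hydroxy boronate F5.
- F5 is oxidised (NaBO3·4H2O, THF/H2O), the precedented course for such adducts, to the syn-C8,C9-diol F6.
- The less hindered allylic O9 is silylated (Et3SiCl, imidazole, −40 °C) to the O9 TES ether F7.
- O8 is angeloylated with the same mixed anhydride to the O8 angelate O9 TES ether F8.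
- HF·pyridine removes all silyl groups and gives 27.

Step 8. Facial selectivity at the C6 aldehyde may be poor if the chelate does not distinguish C8 from C11, and methyl transfer from aluminium may compete.
Fallback (from 14 as obtained, back to 14): the C6 carbinol is oxidised with Dess–Martin periodinane to the α-hydroxy enone F9. It is then reduced under reagent control by Corey–Bakshi–Shibata reduction ((R)-Me-CBS, BH3·SMe2, taking C7 as the large group) to 14 as a single C6 epimer.

Further compounds
F1 | step 13 | iodo C8,C9-diol (O6-TBS, O7-TES, O12-TBS) | CC(C)(C)[Si](C)(C)O[C@@H](/C=C(\C)CC/C=C(/C)I)[C@](O[Si](CC)(CC)CC)(C(=C)CO[Si](C)(C)C(C)(C)C)[C@@H](O)CO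
F2 | step 13 | O9 TES ether of F1 | CC(C)(C)[Si](C)(C)O[C@@H](/C=C(\C)CC/C=C(/C)I)[C@](O[Si](CC)(CC)CC)(C(=C)CO[Si](C)(C)C(C)(C)C)[C@@H](O)CO[Si](CC)(CC)CC
F3 | step 13 | O8 angelate of F2 | CC(C)(C)[Si](C)(C)O[C@@H](/C=C(\C)CC/C=C(/C)I)[C@](O[Si](CC)(CC)CC)(C(=C)CO[Si](C)(C)C(C)(C)C)[C@@H](OC(=O)/C(C)=C\C)CO[Si](CC)(CC)CC
F4 | step 13 | α-angeloyloxy C9 aldehyde with C10 iodide | CC(C)(C)[Si](C)(C)O[C@@H](/C=C(\C)CC/C=C(/C)I)[C@](O[Si](CC)(CC)CC)(C(=C)CO[Si](C)(C)C(C)(C)C)[C@@H](OC(=O)/C(C)=C\C)C=O
F5 | step 14 | ten-membered β-hydroxy boronate (C8–OH, C9–Bpin) | CC(C)(C)[Si](C)(C)O[C@H]1/C=C(\C)CC/C=C(/C)[C@@H](B2OC(C)(C)C(C)(C)O2)[C@H](O)[C@@]1(O[Si](CC)(CC)CC)C(=C)CO[Si](C)(C)C(C)(C)C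
F6 | step 14 | ten-membered syn-C8,C9-diol | CC(C)(C)[Si](C)(C)O[C@H]1/C=C(\C)CC/C=C(/C)[C@@H](O)[C@H](O)[C@@]1(O[Si](CC)(CC)CC)C(=C)CO[Si](C)(C)C(C)(C)C
F7 | step 14 | O9 TES ether of F6 | CC(C)(C)[Si](C)(C)O[C@H]1/C=C(\C)CC/C=C(/C)[C@@H](O[Si](CC)(CC)CC)[C@H](O)[C@@]1(O[Si](CC)(CC)CC)C(=C)CO[Si](C)(C)C(C)(C)C
F8 | step 14 | O8 angelate O9 TES ether | CC(C)(C)[Si](C)(C)O[C@H]1/C=C(\C)CC/C=C(/C)[C@@H](O[Si](CC)(CC)CC)[C@H](OC(=O)/C(C)=C\C)[C@@]1(O[Si](CC)(CC)CC)C(=C)CO[Si](C)(C)C(C)(C)C
F9 | step 8 | α-hydroxy enone (C6 ketone) | O=C(/C=C(\C)CC/C=C(/C)I)[C@](O)(C(=C)CO[Si](C)(C)C(C)(C)C)[C@@H]1COC(C)(C)O1
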